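The data were generated by integration with constants of no real substance; noise was put on by code.

Late times first: the flask called dusk stops rising, with 72.6% at 25.0 h and 72.0% at 40.0 h. The winter run, same charges at 106 °C, stops lower, at 64.3%. I read this stop as dying catalyst, though these readings cannot prove it.

| flask | starting material | protic impurity | free catalyst | stray impurity | temperature | remark | time |
|---|---|---|---|---|---|---|---|
| dusk | 0.12 M | 0.024 M | 0.21 mol% | 44 µM | 100 °C | the very flask that is asked about, followed so far |  |
| winter | 0.12 M | 0.024 M | 0.21 mol% | 44 µM | 106 °C | run made earlier |  |
| flask | 0.12 M | 0.0240 M | 0.21 mol% | 44 µM | 100 °C |  | 2.5 d |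

- dusk (time / h: product / %): 3.00: 22.9; 4.00: 28.9; 6.00: 39.9; 10.0: 55.1; 15.0: 64.4; 25.0: 72.6; 40.0: 72.0
- winter (time / h: product / %): 3.00: 32.5; 4.00: 40.3; 6.00: 49.2; 10.0: 60.4; 15.0: 62.5; 25.0: 63.5; 40.0: 64.3

(standard deviation of a reading: 1 percentage point)

- what is taken out of product is counted as made
- the numbers in the tables scatter with a standard deviation of 1 percentage point
- additions bring no volume worth counting

- product, in percent of the starting material first charged, at 2.5 d
- the remedy with the largest gain of product, or "none" below 2 percentage points (theta / beta / zeta / eta / none)
- product present, with what was taken out counted in, in percent of the starting material first charged, after zeta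
- product present, with what was taken out counted in, in percent of the starting material first charged, after eta

- theta: at 2.5 d add free catalyst, 50.0% of the amount charged, then wait 20 h
- beta: at 2.5 d raise the temperature by 15 K, then wait 20 h
- zeta: at 2.5 d take out 90% of the product then present, then wait 20 h
- eta: change nothing and wait 20 h more

Which numbers must you know well? Not the time. Join the two ends of the dusk run by one exponential, the plateau (the two late readings average 72.3%) and the reading at 6.00 h, and the rise has a time constant of 7.48 h. By 2.5 d the rate is down to 0.0328% of its first value, so waiting adds 0.024 percentage points.

The temperature matters, as the two plateaus show, but this flask stays at 100 °C. The loading is not needed for "now", which is read in this same flask, but it matters for a remedy. So the number to know well is the plateau, 72.3%, good to 0.71 points.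

Now suppose the catalyst dies on a clock while the rate is pseudo-first-order in c(starting material). Then a portion of catalyst gives not an amount of product but a factor by which c(starting material) falls. Suppose also that each protic impurity takes one starting material and each stray impurity takes one free catalyst. Then the working catalyst is 0.173% of the starting material, and the starting material open to it falls from 80.0% to 7.70% at the stop. The natural logarithm of that fall per unit of working catalyst is 1350: call it the capacity.

Now the remedy. Half a charge of fresh catalyst, if the added portion works in full, takes the 7.70% down to 1.86%, a gain of 5.8 points, against the mark of 2 points. So I commit to the plateau for "now", for zeta and for eta, and to theta with that gain.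

The forecast says 72.8%, theta, 73% and 72.8%: “Fresh catalyst should then restart it, while heating, removing product or waiting do nothing.”

The flask gives 72.3%, and theta is best, gaining 5.7 points, while zeta ends at 72.3% and eta at 72.3%. At 60.0 h free catalyst stands at 0.0123% of the catalyst charged, with spent catalyst A at 82.5% and spent catalyst B at 17.5%. The capacity, put to the 7.67% of starting material still free, gives 5.8 points for the added portion, and theta ends at 78.0%.

    starting material + protic impurity → quenched substrate (k = 0.103 L mol⁻¹ min⁻¹, Ea = 63.0 kJ mol⁻¹)
    starting material + free catalyst → catalyst intermediate (k = 42.2 L mol⁻¹ min⁻¹, Ea = 50.0 kJ mol⁻¹)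
    free catalyst → spent catalyst A (k = 0.00387 min⁻¹, Ea = 122 kJ mol⁻¹)
    catalyst intermediate → free catalyst + product (k = 0.965 min⁻¹, Ea = 88.0 kJ mol⁻¹)
    free catalyst + stray impurity → spent catalyst B (k = 16400 L mol⁻¹ min⁻¹, Ea = 55.0 kJ mol⁻¹)
    (constants at 100 °C)

On the neighbour flask with 0.052 mol% of free catalyst, the working catalyst is 0.0153%, so the capacity takes the 80.0% down to 65.0% and gives 15.0% of product. That flask makes 14.1%, with 66% of its starting material still free and spent catalyst B at 70.5% of its catalyst, against 17.5% in the first flask.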